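Abruquinone B is traced back, through the ring B phenol and its benzyl ether, to a 3-aryl-4H-chromene whose hydrogenation sets the only stereocentre (C3, S in the given SMILES).
The pyran ring (ring C) of that chromene is cut at C3–C4 and at O1–C8a, giving a (ring B)-acetaldehyde (O1–C2–C3) and 2-iodo-3,4,5-trimethoxybenzyl bromide (C4 with ring A); the two are joined in one flask as a formal [3+3] annulation.
Enabling feature: C3 carries ring B and sits next to C2–O1, so O1–C2–C3 is an arylacetaldehyde enolate, nucleophilic at C3 and at O1. The C4–C4a–C8a edge of ring A is the matching 1,3-bis-electrophile, and because the two free CH positions of a 3,4,5-trimethoxybenzyl ring are equivalent, C8a is iodinated without a regiochemical question.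
Rings A and B are bought as benzenes; ring C is the only ring formed (step 7). Ring B is oxidised to the quinone last, after its phenol oxygen has served to place the C2–C3 unit by a Claisen rearrangement.
Key step: step 7

Remark: locants are chroman O1, C2, C3, C4, C4a, C5 to C8, C8a; ring A is the benzo ring of the chroman, ring B the quinone ring, ring C the pyran ring.
Remark: the sense of induction in step 8 cannot be assigned in advance for this substrate; the ligand antipode that gives the 3S product is used, both antipodes being available.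

Step 1
Reactants: 1 (3,4,5-trimethoxyphenyl)methanol
Product: 2 (2-iodo-3,4,5-trimethoxyphenyl)methanol
Conditions: NIS (1.05 equiv), CF3CO2H (10 mol %), MeCN, 0 °C to rt
Reagents that add atoms: N-iodosuccinimide O=C1CCC(=O)N1I
Why: Electrophilic aromatic iodination; the two unsubstituted ring positions are equivalent by symmetry and each is ortho and para to a methoxy group, so a single mono-iodide at the future C8a is expected.

Step 2
Reactants: 2 (2-iodo-3,4,5-trimethoxyphenyl)methanol
Product: 3 1-(bromomethyl)-2-iodo-3,4,5-trimethoxybenzene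
Conditions: PBr3 (0.4 equiv), CH2Cl2, 0 °C
Reagents that add atoms: phosphorus tribromide BrP(Br)Br
Why: Conversion of a primary benzylic alcohol into the bromide with PBr3 (SN2 on the phosphite ester), which leaves the aryl iodide and the methyl ethers alone.

Step 3
Reactants: 4 2,3,4-trimethoxyphenol
Product: 5 1-(allyloxy)-2,3,4-trimethoxybenzene
Conditions: allyl bromide, K2CO3, acetone, reflux
Reagents that add atoms: allyl bromide C=CCBr
Why: Williamson O-allylation of the phenol.

Step 4
Reactants: 5 1-(allyloxy)-2,3,4-trimethoxybenzene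
Product: 6 6-allyl-2,3,4-trimethoxyphenol
Conditions: N,N-diethylaniline, 190 °C
Reagents that add atoms: none
Why: Aromatic Claisen rearrangement ([3,3]-sigmatropic shift, then tautomerisation); the only unsubstituted ortho position is C6, so the allyl group should go there and the phenol oxygen is set free again.

Step 5
Reactants: 6 6-allyl-2,3,4-trimethoxyphenol
Product: 7 1-allyl-2-(benzyloxy)-3,4,5-trimethoxybenzene
Conditions: BnBr, K2CO3, DMF, 50 °C
Reagents that add atoms: benzyl bromide BrCc1ccccc1
Why: Williamson benzylation masks the phenol for the enolate chemistry; the benzyl group is removed by hydrogenolysis in step 9.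

Step 6
Reactants: 7 1-allyl-2-(benzyloxy)-3,4,5-trimethoxybenzene
Product: 9 2-[2-(benzyloxy)-3,4,5-trimethoxyphenyl]acetaldehyde, via vicinal diol 8 (not isolated)
Conditions: OsO4 (2 mol %), NaIO4 (4 equiv), 2,6-lutidine (2 equiv), 1,4-dioxane/H2O (3:1), rt; product used crude at once
Reagents that add atoms: sodium periodate [Na+].[O-]I(=O)(=O)=O (oxygen source, relayed by catalytic osmium tetroxide O=[Os](=O)(=O)=O)
Why: Lemieux–Johnson oxidation (catalytic dihydroxylation, then periodate glycol cleavage) shortens the allyl group by one carbon to the arylacetaldehyde, with 2,6-lutidine holding back over-oxidation.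

Step 7
Reactants: 9 2-[2-(benzyloxy)-3,4,5-trimethoxyphenyl]acetaldehyde; 3 1-(bromomethyl)-2-iodo-3,4,5-trimethoxybenzene
Product: 12 3-[2-(benzyloxy)-3,4,5-trimethoxyphenyl]-6,7,8-trimethoxy-4H-chromene, via potassium enolate 10 (not isolated), via racemic 2,3-diarylpropanal 11 (not isolated)
Conditions: KN(SiMe3)2 (1.05 equiv), toluene–THF (9:1), −78 °C, slow addition of 9; then 3, −78 to 0 °C; then CuI (10 mol %), 1,10-phenanthroline (20 mol %), Cs2CO3 (2 equiv), 105 °C, same flask, argon
Reagents that add atoms: none
Why: Proposed new method: deprotonation of 9 gives the soft α-aryl enolate 10 (the O1–C2–C3 unit), which is C-benzylated by the benzylic bromide of 3 in an SN2 reaction (C3–C4) to aldehyde 11; Cs2CO3 then re-enolises 11 and monovalent copper couples the enolate oxygen with the neighbouring aryl iodide (oxidative addition at C8a–I, then C–O reductive elimination; O1–C8a) to give the cyclic enol ether 12. The closest known reaction type is the copper-catalysed intramolecular O-arylation of ketone and 1,3-dicarbonyl enolates that carry a 2-halobenzyl or 2-haloaryl group (4H-chromenes, benzofurans), also run as a one-pot C-benzylation/O-arylation of β-keto esters with 2-halobenzyl halides; an unstabilised aldehyde enolate has not been shown in this role, hence the label. Ring C closes in the second stage as a six-membered ring by attack of the enolate oxygen on C8a with the leaving C–I bond outside the ring (a 6-exo-type Ullmann closure through a seven-membered copper chelate). No stereocentre results: C3 of 11 is racemic and labile and becomes trigonal in 12, so C3 is left to step 8. The selectivities needed are C- over O-benzylation and mono- over dialkylation, served by the soft benzylic bromide and a preformed stoichiometric enolate at −78 °C, and O- over C-arylation, secured because C-arylation would have to form a benzocyclobutene while the enolate geometry with O1 cis to C4 is reached by reversible protonation.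

Step 8
Reactants: 12 3-[2-(benzyloxy)-3,4,5-trimethoxyphenyl]-6,7,8-trimethoxy-4H-chromene
Product: 13 (3S)-3-[2-(benzyloxy)-3,4,5-trimethoxyphenyl]-6,7,8-trimethoxychromane
Conditions: [Ir(cod)(L*)][B(C6H3(CF3)2)4] (1 mol %; L* = chiral bicyclic pyridine–phosphinite P,N ligand), H2 (50 bar), CH2Cl2, rt
Reagents that add atoms: none
Why: Iridium-catalysed asymmetric hydrogenation of a trisubstituted, aryl-bearing cyclic enol ether (a reaction type established on 4H-chromenes and 3-aryl-2H-chromenes); the chiral P,N ligand should differentiate the enantiotopic faces of C2=C3 so that hydrogen reaches C3 from the face that gives 3S, while the benzyl and methyl ethers stay inert.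

Step 9
Reactants: 13 (3S)-3-[2-(benzyloxy)-3,4,5-trimethoxyphenyl]-6,7,8-trimethoxychromane
Product: 14 2,3,4-trimethoxy-6-[(3S)-6,7,8-trimethoxychroman-3-yl]phenol
Conditions: H2 (1 atm), Pd/C (10 %), EtOAc/EtOH, rt
Reagents that add atoms: none
Why: Hydrogenolysis of the benzyl aryl ether over Pd/C, which should leave the chroman, the methyl ethers and the C3 stereocentre untouched.

Step 10
Reactants: 14 2,3,4-trimethoxy-6-[(3S)-6,7,8-trimethoxychroman-3-yl]phenol
Product: 15 abruquinone B, 2,3-dimethoxy-5-[(3S)-6,7,8-trimethoxychroman-3-yl]-1,4-benzoquinone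
Conditions: PhI(OAc)2 (1.2 equiv), MeCN/H2O (2:1), 0 °C
Reagents that add atoms: water O
Why: Oxidative demethylation of a para-methoxyphenol with PhI(OAc)2 (phenol oxidation, water addition para to the phenol oxygen, loss of methanol) should give the para-quinone only on ring B, the one ring with a free phenol, and the weakly acidic medium avoids base-induced tautomerisation of the alkylquinone that could scramble C3.

Compound list
1 | (3,4,5-trimethoxyphenyl)methanol | COc1cc(CO)cc(OC)c1OC | starting material
2 | (2-iodo-3,4,5-trimethoxyphenyl)methanol | COc1cc(CO)c(I)c(OC)c1OC | intermediate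
3 | 1-(bromomethyl)-2-iodo-3,4,5-trimethoxybenzene | COc1cc(CBr)c(I)c(OC)c1OC | intermediate
4 | 2,3,4-trimethoxyphenol | COc1ccc(O)c(OC)c1OC | starting material
5 | 1-(allyloxy)-2,3,4-trimethoxybenzene | COc1ccc(OCC=C)c(OC)c1OC | intermediate
6 | 6-allyl-2,3,4-trimethoxyphenol | COc1cc(CC=C)c(O)c(OC)c1OC | intermediate
7 | 1-allyl-2-(benzyloxy)-3,4,5-trimethoxybenzene | COc1cc(CC=C)c(OCc2ccccc2)c(OC)c1OC | intermediate
8 | 3-[2-(benzyloxy)-3,4,5-trimethoxyphenyl]propane-1,2-diol (racemic, not isolated) | COc1cc(CC(O)CO)c(OCc2ccccc2)c(OC)c1OC | intermediate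
9 | 2-[2-(benzyloxy)-3,4,5-trimethoxyphenyl]acetaldehyde | COc1cc(CC=O)c(OCc2ccccc2)c(OC)c1OC | intermediate
10 | potassium 2-[2-(benzyloxy)-3,4,5-trimethoxyphenyl]ethen-1-olate (not isolated) | COc1cc(C=C[O-])c(OCc2ccccc2)c(OC)c1OC.[K+] | intermediate
11 | 2-[2-(benzyloxy)-3,4,5-trimethoxyphenyl]-3-(2-iodo-3,4,5-trimethoxyphenyl)propanal (racemic, not isolated) | COc1cc(C(C=O)Cc2cc(OC)c(OC)c(OC)c2I)c(OCc2ccccc2)c(OC)c1OC | intermediate
12 | 3-[2-(benzyloxy)-3,4,5-trimethoxyphenyl]-6,7,8-trimethoxy-4H-chromene | COc1cc(C2=COc3c(cc(OC)c(OC)c3OC)C2)c(OCc2ccccc2)c(OC)c1OC | intermediate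
13 | (3S)-3-[2-(benzyloxy)-3,4,5-trimethoxyphenyl]-6,7,8-trimethoxychromane | COc1cc([C@H]2COc3c(cc(OC)c(OC)c3OC)C2)c(OCc2ccccc2)c(OC)c1OC | intermediate
14 | 2,3,4-trimethoxy-6-[(3S)-6,7,8-trimethoxychroman-3-yl]phenol | COc1cc([C@H]2COc3c(cc(OC)c(OC)c3OC)C2)c(O)c(OC)c1OC | intermediate
15 | abruquinone B, 2,3-dimethoxy-5-[(3S)-6,7,8-trimethoxychroman-3-yl]-1,4-benzoquinone | COC1=C(OC)C(=O)C([C@H]2COc3c(cc(OC)c(OC)c3OC)C2)=CC1=O | target

Total step count: 10. Longest linear sequence: 8 steps (from 4 to 15, steps 3 to 10).

Steps most likely to fail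

Step 7 (Proposed new method). In the first stage the aldehyde enolate may be benzylated on oxygen, benzylated twice, or lost to aldol self-condensation; in the second stage the C–O coupling at the hindered, electron-rich aryl iodide may be too slow. The fallback uses known chemistry only, sets out from 9 and comes back at 13, so it also replaces step 8. Pinnick oxidation (NaClO2, NaH2PO4, 2-methyl-2-butene, t-BuOH/H2O) should give 2-[2-(benzyloxy)-3,4,5-trimethoxyphenyl]acetic acid F1. Activation as the mixed pivalic anhydride (pivaloyl chloride, Et3N, THF) and acylation of lithiated (S)-4-benzyl-2-oxazolidinone (n-BuLi) should give (S)-4-benzyl-3-{[2-(benzyloxy)-3,4,5-trimethoxyphenyl]acetyl}oxazolidin-2-one F2. Evans alkylation (NaN(SiMe3)2, THF, −78 °C, then 3) should give the alkylated imide F3, with the S centre set by attack of 3 on the chelated Z-enolate anti to the benzyl group of the auxiliary. Reductive removal of the auxiliary (LiBH4, Et2O/H2O, 0 °C) should give (S)-2-[2-(benzyloxy)-3,4,5-trimethoxyphenyl]-3-(2-iodo-3,4,5-trimethoxyphenyl)propan-1-ol F4. Copper-catalysed intramolecular O-arylation of the primary alcohol (CuI, 1,10-phenanthroline, Cs2CO3, toluene, 110 °C) then closes ring C to 13.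

Step 8. Facial selectivity may be poor or turnover low on the hindered enol ether, and the acidic iridium hydride may decompose the enol ether. The fallback sets out from 12 and comes back at 13. Mild aqueous acid (0.5 M HCl, THF, rt) should hydrolyse the enol ether to 3-[2-(benzyloxy)-3,4,5-trimethoxyphenyl]-6,7,8-trimethoxychroman-2-ol F5, which is in equilibrium with its open hydroxy aldehyde and is labile at C3. Dynamic kinetic resolution by asymmetric hydrogenation of this α-aryl aldehyde (RuCl2[(S)-Xyl-SDP][(R,R)-DPEN] or its mirror image, whichever gives the S alcohol, KOtBu, i-PrOH, H2 50 atm) should give 6-[(S)-2-[2-(benzyloxy)-3,4,5-trimethoxyphenyl]-3-hydroxypropyl]-2,3,4-trimethoxyphenol F6. Mitsunobu etherification (PPh3, diisopropyl azodicarboxylate, THF, 0 °C) then closes ring C to 13.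

Step 6. The oxidative cleavage may over-oxidise the aldehyde or attack the electron-rich ring, and the arylacetaldehyde may be lost to self-condensation on isolation. The fallback sets out from 4 and comes back at 9, replacing steps 3 to 6 with a non-oxidative release of the aldehyde. Magnesium-mediated ortho-formylation (MgCl2, Et3N, paraformaldehyde, MeCN, reflux) should give 2-hydroxy-3,4,5-trimethoxybenzaldehyde F7. Benzylation (BnBr, K2CO3, DMF) should give 2-(benzyloxy)-3,4,5-trimethoxybenzaldehyde F8. Wittig homologation ([Ph3PCH2OMe]Cl, KOtBu, THF, 0 °C) should give 1-(benzyloxy)-2,3,4-trimethoxy-6-(2-methoxyvinyl)benzene F9 as an E/Z mixture. Hydrolysis of the enol ether (1 M HCl, THF, rt) then gives 9, used crude in step 7.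

Further compounds
F1 | step 7 | 2-[2-(benzyloxy)-3,4,5-trimethoxyphenyl]acetic acid | COc1cc(CC(=O)O)c(OCc2ccccc2)c(OC)c1OC
F2 | step 7 | (S)-4-benzyl-3-{[2-(benzyloxy)-3,4,5-trimethoxyphenyl]acetyl}oxazolidin-2-one | COc1cc(CC(=O)N2[C@@H](Cc3ccccc3)COC2=O)c(OCc2ccccc2)c(OC)c1OC
F3 | step 7 | (S)-4-benzyl-3-[(S)-2-[2-(benzyloxy)-3,4,5-trimethoxyphenyl]-3-(2-iodo-3,4,5-trimethoxyphenyl)propanoyl]oxazolidin-2-one | COc1cc([C@H](Cc2cc(OC)c(OC)c(OC)c2I)C(=O)N2[C@@H](Cc3ccccc3)COC2=O)c(OCc2ccccc2)c(OC)c1OC
F4 | step 7 | (S)-2-[2-(benzyloxy)-3,4,5-trimethoxyphenyl]-3-(2-iodo-3,4,5-trimethoxyphenyl)propan-1-ol | COc1cc([C@H](Cc2cc(OC)c(OC)c(OC)c2I)CO)c(OCc2ccccc2)c(OC)c1OC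
F5 | step 8 | 3-[2-(benzyloxy)-3,4,5-trimethoxyphenyl]-6,7,8-trimethoxychroman-2-ol (mixture of stereoisomers) | COc1cc(C2Cc3cc(OC)c(OC)c(OC)c3OC2O)c(OCc2ccccc2)c(OC)c1OC
F6 | step 8 | 6-[(S)-2-[2-(benzyloxy)-3,4,5-trimethoxyphenyl]-3-hydroxypropyl]-2,3,4-trimethoxyphenol | COc1cc([C@H](Cc2cc(OC)c(OC)c(OC)c2O)CO)c(OCc2ccccc2)c(OC)c1OC
F7 | step 6 | 2-hydroxy-3,4,5-trimethoxybenzaldehyde | COc1cc(C=O)c(O)c(OC)c1OC
F8 | step 6 | 2-(benzyloxy)-3,4,5-trimethoxybenzaldehyde | COc1cc(C=O)c(OCc2ccccc2)c(OC)c1OC
F9 | step 6 | 1-(benzyloxy)-2,3,4-trimethoxy-6-(2-methoxyvinyl)benzene (E/Z mixture) | COC=Cc1cc(OC)c(OC)c(OC)c1OCc1ccccc1
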